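Everything rests on opening the eight-membered ring at the bond between Cc, the methine next to the indane that carries a 4-hydroxyphenyl group, and the ortho carbon of ring B, the resorcinol ring on C3 of the dihydrobenzofuran. That carbon lies ortho to one ring B oxygen and para to the other, and Cc is para-oxybenzylic, so the bond is made by ionising a carbinol at Cc and letting ring B trap the cation. This single Friedel–Crafts alkylation closes the eight-membered ring and sets Cc. Its precursor is a ring-opened, permethylated indane whose three ring substituents are already 1,2-cis and 2,3-trans, assembled from an enantioenriched indanone and an enantioenriched 4-bromodihydrobenzofuran.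

Key step: step 15

Labels: Ca, Ce and Cb are the three sp3 carbons of the indane (Ca bears the 4-oxyphenyl group, Ce the benzofuran ring, Cb the one-carbon substituent Cc). Ring B is the 3,5-dioxygenated aryl group on C3 of the dihydrobenzofuran. DHB stands for the substituent (2R,3R)-3-(3,5-dimethoxyphenyl)-6-methoxy-2-(4-methoxyphenyl)-2,3-dihydro-1-benzofuran-4-yl.

Assumption: 11 and 19 are bought as catalogue compounds.

Remark: in steps 4 and 6 the ligand antipode named is the one expected from the usual models; the configuration drawn is what is needed, and the mirror-image ligand would be used if the sense of induction were opposite.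

Step 1
Reactants: 1 1-bromo-3,5-dimethoxybenzene; 2 3,5-dimethoxybenzoyl chloride
Product: 4 (2-bromo-6-hydroxy-4-methoxyphenyl)(3,5-dimethoxyphenyl)methanone, via methyl ether ketone 3 (not isolated)
Conditions: AlCl3 (2.5 equiv), CH2Cl2, 0 °C, then 40 °C
Reagents that add atoms: none
Why: Friedel–Crafts acylation should go to the carbon of 1 that is para to one methoxy group and ortho to the other (the position next to bromine, less hindered than the one between the two methoxy groups), and the AlCl3 chelate between the new ketone and its ortho methoxy group should then cleave only that methyl ether.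

Step 2
Reactants: 4 (2-bromo-6-hydroxy-4-methoxyphenyl)(3,5-dimethoxyphenyl)methanone; 5 4-methoxybenzyl chloride
Product: 6 {2-bromo-4-methoxy-6-[(4-methoxybenzyl)oxy]phenyl}(3,5-dimethoxyphenyl)methanone
Conditions: K2CO3, NaI (10 mol %), DMF, 60 °C
Reagents that add atoms: none
Why: Williamson etherification of the phenol installs the benzylic CH2 and the 4-methoxyphenyl ring that become C2 of the dihydrobenzofuran and its aryl group.

Step 3
Reactants: 6 {2-bromo-4-methoxy-6-[(4-methoxybenzyl)oxy]phenyl}(3,5-dimethoxyphenyl)methanone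
Product: 7 hydrazone of 6
Conditions: N2H4·H2O (10 equiv), AcOH (cat.), n-BuOH, 110 °C
Reagents that add atoms: hydrazine hydrate, NN.O
Why: Condensation of the hindered diaryl ketone with excess hydrazine under forcing conditions should give the free hydrazone, the electron-rich aryl bromide being inert to substitution without a metal catalyst.

Step 4
Reactants: 7 hydrazone of 6
Product: 9 (2S,3R)-4-bromo-3-(3,5-dimethoxyphenyl)-6-methoxy-2-(4-methoxyphenyl)-2,3-dihydro-1-benzofuran (2,3-cis), via diazo compound 8 (not isolated)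
Conditions: MnO2, CH2Cl2, 0 °C, filter; then Rh2(R-PTAD)4 (1 mol %), CH2Cl2, 0 °C
Reagents that add atoms: none
Why: Oxidation gives the diaryldiazomethane, and the chiral dirhodium donor/donor carbene should insert into the benzylic O–CH2 bond (enantioselective intramolecular C–H insertion), the catalyst fixing C3 as R and the concerted five-ring transition state placing the two aryl groups cis.

Step 5
Reactants: 9 (2S,3R)-4-bromo-3-(3,5-dimethoxyphenyl)-6-methoxy-2-(4-methoxyphenyl)-2,3-dihydro-1-benzofuran
Product: 10 (2R,3R)-4-bromo-3-(3,5-dimethoxyphenyl)-6-methoxy-2-(4-methoxyphenyl)-2,3-dihydro-1-benzofuran (2,3-trans)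
Conditions: CF3CO2H (10 equiv), CH2Cl2, 0 to 23 °C
Reagents that add atoms: none
Why: Acid reversibly ionises the para-methoxybenzylic C2–O bond and the phenol recloses to the thermodynamically preferred 2,3-trans ring (epimerisation at C2 by ring opening and reclosure), C3 staying untouched because reclosure should outrun loss of its proton.

Step 6
Reactants: 11 ethyl (E)-4-(benzyloxy)but-2-enoate; 12 3,5-dimethoxyphenylboronic acid
Product: 13 ethyl (3R)-4-(benzyloxy)-3-(3,5-dimethoxyphenyl)butanoate
Conditions: [Rh(acac)(C2H4)2] (3 mol %), (S)-BINAP (3.3 mol %), dioxane/H2O (10:1), 100 °C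
Reagents that add atoms: none
Why: Hayashi–Miyaura asymmetric conjugate addition, in which the aryl–rhodium–BINAP species should add to one face of the (E)-enoate (the si face at C2 in the usual model) and so set the benzylic center as R.

Step 7
Reactants: 13 ethyl (3R)-4-(benzyloxy)-3-(3,5-dimethoxyphenyl)butanoate
Product: 14 (3R)-4-(benzyloxy)-3-(3,5-dimethoxyphenyl)butanoic acid
Conditions: LiOH, THF/H2O (3:1), 23 °C; then 1 M HCl
Reagents that add atoms: lithium hydroxide, [Li+].[OH-]
Why: Saponification of the ethyl ester, which leaves the non-acidic stereocenter untouched.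

Step 8
Reactants: 14 (3R)-4-(benzyloxy)-3-(3,5-dimethoxyphenyl)butanoic acid
Product: 16 (3R)-3-[(benzyloxy)methyl]-5,7-dimethoxy-2,3-dihydro-1H-inden-1-one, via mixed anhydride 15 (not isolated)
Conditions: (CF3CO)2O (2 equiv), CH2Cl2, 0 to 23 °C
Reagents that add atoms: none
Why: Intramolecular Friedel–Crafts acylation by the mixed trifluoroacetic anhydride at the ring carbon that is ortho to the side chain and ortho/para to the two methoxy groups, under conditions mild enough for the benzyl ether.

Step 9
Reactants: 16 (3R)-3-[(benzyloxy)methyl]-5,7-dimethoxy-2,3-dihydro-1H-inden-1-one; 10 (2R,3R)-4-bromo-3-(3,5-dimethoxyphenyl)-6-methoxy-2-(4-methoxyphenyl)-2,3-dihydro-1-benzofuran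
Product: 17 (3R)-3-[(benzyloxy)methyl]-2-DHB-5,7-dimethoxy-2,3-dihydro-1H-inden-1-one (2,3-trans)
Conditions: Pd2(dba)3 (2.5 mol %), XPhos (6 mol %), NaOt-Bu (2.2 equiv), toluene, 80 °C
Reagents that add atoms: none
Why: Palladium-catalysed α-arylation of the ketone enolate at its only enolisable carbon, the bulky biarylphosphine coping with the ortho-substituted bromide; the new C2 center settles trans and is erased in the next step.

Step 10
Reactants: 17 (3R)-3-[(benzyloxy)methyl]-2-DHB-5,7-dimethoxy-2,3-dihydro-1H-inden-1-one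
Product: 18 (1S)-1-[(benzyloxy)methyl]-2-DHB-4,6-dimethoxy-1H-inden-3-yl trifluoromethanesulfonate
Conditions: KHMDS (1.0 equiv), THF, −78 °C; then PhNTf2, −78 to 0 °C
Reagents that add atoms: N-phenylbis(trifluoromethanesulfonimide), O=S(=O)(N(c1ccccc1)S(=O)(=O)C(F)(F)F)C(F)(F)F
Why: Deprotonation of the α-aryl ketone and O-sulfonylation (enol triflate formation), with no more than one equivalent of base so that the indene C1–H is not deprotonated.

Step 11
Reactants: 18 (1S)-1-[(benzyloxy)methyl]-2-DHB-4,6-dimethoxy-1H-inden-3-yl trifluoromethanesulfonate; 19 (4-methoxyphenyl)zinc iodide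
Product: 20 (1S)-1-[(benzyloxy)methyl]-2-DHB-4,6-dimethoxy-3-(4-methoxyphenyl)-1H-indene
Conditions: Pd(OAc)2 (5 mol %), SPhos (10 mol %), THF, 50 °C
Reagents that add atoms: none
Why: Negishi coupling of the enol triflate needs no added base, so the C1 stereocenter of the indene is not exposed to base-mediated 1,3-hydrogen shift.

Step 12
Reactants: 20 (1S)-1-[(benzyloxy)methyl]-2-DHB-4,6-dimethoxy-3-(4-methoxyphenyl)-1H-indene
Product: 21 [(1R,2R,3R)-2-DHB-4,6-dimethoxy-3-(4-methoxyphenyl)-2,3-dihydro-1H-inden-1-yl]methanol (all-cis)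
Conditions: H2 (5 bar), Pd(OH)2/C, EtOAc/EtOH (1:1), 23 °C
Reagents that add atoms: none
Why: Heterogeneous hydrogenation should add both hydrogens to the tetrasubstituted indene bond from the face opposite the C1 substituent (syn addition), setting Ca and Ce cis to each other and cis to the CH2O group, while the same catalyst removes the benzyl ether by hydrogenolysis.

Step 13
Reactants: 21 [(1R,2R,3R)-2-DHB-4,6-dimethoxy-3-(4-methoxyphenyl)-2,3-dihydro-1H-inden-1-yl]methanol
Product: 23 (1S,2R,3R)-2-DHB-4,6-dimethoxy-3-(4-methoxyphenyl)-2,3-dihydro-1H-indene-1-carbaldehyde (1,2-trans, 2,3-cis), via all-cis aldehyde 22 (not isolated)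
Conditions: Dess–Martin periodinane, CH2Cl2, 0 to 23 °C; then DBU (0.3 equiv), 23 °C
Reagents that add atoms: none
Why: Dess–Martin oxidation followed by base-mediated epimerisation through the enol should move the formyl group to the less crowded face, trans to the neighbouring aryl group, which inverts Cb to the configuration of the target.

Step 14
Reactants: 23 (1S,2R,3R)-2-DHB-4,6-dimethoxy-3-(4-methoxyphenyl)-2,3-dihydro-1H-indene-1-carbaldehyde; 24 (4-methoxyphenyl)magnesium bromide
Product: 25 (4-methoxyphenyl)[(1S,2R,3R)-2-DHB-4,6-dimethoxy-3-(4-methoxyphenyl)-2,3-dihydro-1H-inden-1-yl]methanol (both carbinol epimers)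
Conditions: THF, −78 to 0 °C; aq. NH4Cl
Reagents that add atoms: none
Why: Grignard addition to the aldehyde gives the para-methoxybenzylic alcohol as a mixture of carbinol epimers, which does not matter because this center is ionised in the next step.

Step 15
Reactants: 25 (4-methoxyphenyl)[(1S,2R,3R)-2-DHB-4,6-dimethoxy-3-(4-methoxyphenyl)-2,3-dihydro-1H-inden-1-yl]methanol
Product: 27 octamethyl ether of the target, via benzylic cation 26 (not isolated)
Conditions: TfOH (5 mol %), (CF3)2CHOH/CH2Cl2 (1:4), 0.002 M, −20 to 0 °C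
Reagents that add atoms: none
Why: Acid in the fluorinated alcohol ionises the para-methoxybenzylic alcohol to cation 26, and an ortho carbon of ring B (ortho to one methoxy group and para to the other; the two ortho carbons are equivalent) attacks Cc and loses a proton, an intramolecular Friedel–Crafts alkylation of the kind that closes the seven-membered rings of related stilbene oligomers under acid. The eight-membered ring closes with the arene C=C bond inside the new ring (8-endo with respect to the nucleophilic π bond) and the leaving group outside it. Cc is set by allylic 1,3-strain: the cation should keep the Cb–H bond in its plane, ring B is tethered through Ce and must attack from the Ce face, and the 4-methoxyphenyl group therefore ends anti to the indane arene, as in the target. The step needs chemoselectivity among four electron-rich rings and must outrun E1 loss of the Cb proton. The 2,3-trans and 1,3-trans arrangement on the indane makes closure onto the benzofuran arene (a trans-fused diquinane) or onto the aryl group on Ca (a bridged bicyclo[3.2.1]octane) geometrically impossible, and catalytic acid at low temperature and high dilution disfavours elimination and intermolecular alkylation.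

Step 16
Reactants: 27 octamethyl ether of the target
Product: 28 target
Conditions: BBr3 (16 equiv), CH2Cl2, −78 to 23 °C; then MeOH, H2O
Reagents that add atoms: none
Why: Lewis-acid cleavage of the eight aryl methyl ethers with BBr3, the usual end game for permethylated stilbene oligomers; the trans dihydrobenzofuran is the thermodynamic isomer, so reversible opening of its benzylic C–O bond should reclose to the same ring, and no stereocenter is acidic.

Compound list

1 | 1-bromo-3,5-dimethoxybenzene | COc1cc(Br)cc(OC)c1 | starting material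
2 | 3,5-dimethoxybenzoyl chloride | COc1cc(cc(OC)c1)C(Cl)=O | starting material
3 | (2-bromo-4,6-dimethoxyphenyl)(3,5-dimethoxyphenyl)methanone | COc1cc(OC)c(C(=O)c2cc(OC)cc(OC)c2)c(Br)c1 | intermediate
4 | (2-bromo-6-hydroxy-4-methoxyphenyl)(3,5-dimethoxyphenyl)methanone | COc1cc(O)c(C(=O)c2cc(OC)cc(OC)c2)c(Br)c1 | intermediate
5 | 4-methoxybenzyl chloride | COc1ccc(CCl)cc1 | starting material
6 | {2-bromo-4-methoxy-6-[(4-methoxybenzyl)oxy]phenyl}(3,5-dimethoxyphenyl)methanone | COc1ccc(COc2cc(OC)cc(Br)c2C(=O)c2cc(OC)cc(OC)c2)cc1 | intermediate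
7 | hydrazone of 6 (C=N–NH2, E/Z mixture) | COc1ccc(COc2cc(OC)cc(Br)c2C(=NN)c2cc(OC)cc(OC)c2)cc1 | intermediate
8 | 1-bromo-2-[diazo(3,5-dimethoxyphenyl)methyl]-5-methoxy-3-[(4-methoxybenzyl)oxy]benzene | COc1ccc(COc2cc(OC)cc(Br)c2C(=[N+]=[N-])c2cc(OC)cc(OC)c2)cc1 | intermediate
9 | (2S,3R)-4-bromo-3-(3,5-dimethoxyphenyl)-6-methoxy-2-(4-methoxyphenyl)-2,3-dihydro-1-benzofuran (cis) | Brc1cc(OC)cc2O[C@H](c3ccc(OC)cc3)[C@H](c3cc(OC)cc(OC)c3)c12 | intermediate
10 | (2R,3R)-4-bromo-3-(3,5-dimethoxyphenyl)-6-methoxy-2-(4-methoxyphenyl)-2,3-dihydro-1-benzofuran (trans) | Brc1cc(OC)cc2O[C@@H](c3ccc(OC)cc3)[C@H](c3cc(OC)cc(OC)c3)c12 | intermediate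
11 | ethyl (E)-4-(benzyloxy)but-2-enoate | CCOC(=O)/C=C/COCc1ccccc1 | starting material
12 | 3,5-dimethoxyphenylboronic acid | COc1cc(cc(OC)c1)B(O)O | starting material
13 | ethyl (3R)-4-(benzyloxy)-3-(3,5-dimethoxyphenyl)butanoate | CCOC(=O)C[C@@H](COCc1ccccc1)c1cc(OC)cc(OC)c1 | intermediate
14 | (3R)-4-(benzyloxy)-3-(3,5-dimethoxyphenyl)butanoic acid | OC(=O)C[C@@H](COCc1ccccc1)c1cc(OC)cc(OC)c1 | intermediate
15 | (3R)-4-(benzyloxy)-3-(3,5-dimethoxyphenyl)butanoic trifluoroacetic anhydride | O=C(C[C@@H](COCc1ccccc1)c1cc(OC)cc(OC)c1)OC(=O)C(F)(F)F | intermediate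
16 | (3R)-3-[(benzyloxy)methyl]-5,7-dimethoxy-2,3-dihydro-1H-inden-1-one | COc1cc(OC)c2C(=O)C[C@@H](COCc3ccccc3)c2c1 | intermediate
17 | (3R)-3-[(benzyloxy)methyl]-2-DHB-5,7-dimethoxy-2,3-dihydro-1H-inden-1-one, 2,3-trans | O=C1c2c(OC)cc(OC)cc2[C@H](COCc2ccccc2)[C@H]1c1cc(OC)cc2O[C@@H](c3ccc(OC)cc3)[C@H](c3cc(OC)cc(OC)c3)c12 | intermediate
18 | (1S)-1-[(benzyloxy)methyl]-2-DHB-4,6-dimethoxy-1H-inden-3-yl trifluoromethanesulfonate | FC(F)(F)S(=O)(=O)OC1=C(c2cc(OC)cc3O[C@@H](c4ccc(OC)cc4)[C@H](c4cc(OC)cc(OC)c4)c23)[C@@H](COCc2ccccc2)c2cc(OC)cc(OC)c12 | intermediate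
19 | (4-methoxyphenyl)zinc iodide (0.5 M in THF) | COc1ccc([Zn]I)cc1 | starting material
20 | (1S)-1-[(benzyloxy)methyl]-2-DHB-4,6-dimethoxy-3-(4-methoxyphenyl)-1H-indene | COc1ccc(C2=C(c3cc(OC)cc4O[C@@H](c5ccc(OC)cc5)[C@H](c5cc(OC)cc(OC)c5)c34)[C@@H](COCc3ccccc3)c3cc(OC)cc(OC)c23)cc1 | intermediate
21 | [(1R,2R,3R)-2-DHB-4,6-dimethoxy-3-(4-methoxyphenyl)-2,3-dihydro-1H-inden-1-yl]methanol (all-cis) | COc1ccc([C@@H]2c3c(OC)cc(OC)cc3[C@H](CO)[C@@H]2c2cc(OC)cc3O[C@@H](c4ccc(OC)cc4)[C@H](c4cc(OC)cc(OC)c4)c23)cc1 | intermediate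
22 | (1R,2R,3R)-2-DHB-4,6-dimethoxy-3-(4-methoxyphenyl)-2,3-dihydro-1H-indene-1-carbaldehyde (all-cis) | COc1ccc([C@@H]2c3c(OC)cc(OC)cc3[C@H](C=O)[C@@H]2c2cc(OC)cc3O[C@@H](c4ccc(OC)cc4)[C@H](c4cc(OC)cc(OC)c4)c23)cc1 | intermediate
23 | (1S,2R,3R)-2-DHB-4,6-dimethoxy-3-(4-methoxyphenyl)-2,3-dihydro-1H-indene-1-carbaldehyde (1,2-trans, 2,3-cis) | COc1ccc([C@@H]2c3c(OC)cc(OC)cc3[C@@H](C=O)[C@@H]2c2cc(OC)cc3O[C@@H](c4ccc(OC)cc4)[C@H](c4cc(OC)cc(OC)c4)c23)cc1 | intermediate
24 | (4-methoxyphenyl)magnesium bromide | COc1ccc([Mg]Br)cc1 | starting material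
25 | (4-methoxyphenyl)[(1S,2R,3R)-2-DHB-4,6-dimethoxy-3-(4-methoxyphenyl)-2,3-dihydro-1H-inden-1-yl]methanol, both carbinol epimers | COc1ccc([C@@H]2c3c(OC)cc(OC)cc3[C@@H](C(O)c3ccc(OC)cc3)[C@@H]2c2cc(OC)cc3O[C@@H](c4ccc(OC)cc4)[C@H](c4cc(OC)cc(OC)c4)c23)cc1 | intermediate
26 | para-methoxybenzylic cation formed from 25 by loss of hydroxide | COc1ccc([C@@H]2c3c(OC)cc(OC)cc3[C@@H]([CH+]c3ccc(OC)cc3)[C@@H]2c2cc(OC)cc3O[C@@H](c4ccc(OC)cc4)[C@H](c4cc(OC)cc(OC)c4)c23)cc1 | intermediate
27 | octamethyl ether of the target | COc1ccc([C@@H]2c3c(OC)cc(OC)cc3[C@H]3[C@H](c4ccc(OC)cc4)c4c(OC)cc(OC)cc4[C@@H]4c5c(cc(OC)cc5[C@H]23)O[C@H]4c2ccc(OC)cc2)cc1 | intermediate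
28 | target | Oc1ccc([C@@H]2c3c(O)cc(O)cc3[C@H]3[C@H](c4ccc(O)cc4)c4c(O)cc(O)cc4[C@@H]4c5c(cc(O)cc5[C@H]23)O[C@H]4c2ccc(O)cc2)cc1 | target

Total step count: 16.
Longest linear sequence: 13 steps (steps 1 to 5, then 9 to 16); the indanone branch (steps 6 to 8) joins at step 9.

Steps most likely to fail

Step 15. The cation may lose the proton on Cb faster than the eight-membered ring closes (E1 to the exocyclic stilbene, which erases Cb and then allows five-ring closure onto the benzofuran arene), or intermolecular alkylation may compete. The fallback changes the order in which the two aryl–Cc bonds are made and sets out from aldehyde 23. Sc(OTf)3 (10 mol %) in CH2Cl2/(CF3)2CHOH at high dilution should let ring B add to the activated formyl group, an intramolecular Friedel–Crafts hydroxyalkylation in which the ring exists before any cation next to the Cb–H bond is formed. This gives the ring-closed carbinol F1 (both epimers at Cc). F1 is then ionised with TfOH (5 mol %) in the presence of anisole (10 equiv), whose para carbon should attack the ring-B-stabilised cation from the face opposite the indane arene and so place the 4-methoxyphenyl group as in the target. The fallback comes back to the route at 27.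

Step 4. The di-ortho-substituted diazo compound may form azine or react sluggishly, and the crowded carbene may insert with poor enantio- or diastereocontrol. The fallback gives up the catalytic asymmetric step and sets out from hydroxy ketone 4. NaBH4 in MeOH at 0 °C reduces it to the ortho-hydroxybenzhydrol 3-bromo-2-[(3,5-dimethoxyphenyl)(hydroxy)methyl]-5-methoxyphenol F2. F2 with (4-methoxybenzyl)dimethylsulfonium tetrafluoroborate and Cs2CO3 in CH2Cl2 should form the ortho-quinone methide, which the sulfonium ylide captures in a [4+1] annulation (1,4-addition, then 5-exo displacement of dimethyl sulfide) to give the racemic trans-dihydrobenzofuran F3. Preparative chromatography on a chiral stationary phase then delivers 10, where the fallback comes back to the route.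

Step 12. The tetrasubstituted, triaryl-substituted double bond may reduce slowly, the catalyst may shift the double bond and erase C1, the benzylic C–O bond of the dihydrobenzofuran may be hydrogenolysed, or facial selectivity may be poor.

Further compounds

F1 | step 15 | ring-closed carbinol: octamethyl ether of the target in which the 4-methoxyphenyl group on Cc is replaced by OH (both epimers at Cc) | COc1ccc([C@@H]2c3c(OC)cc(OC)cc3[C@H]3C(O)c4c(OC)cc(OC)cc4[C@@H]4c5c(cc(OC)cc5[C@H]23)O[C@H]4c2ccc(OC)cc2)cc1
F2 | step 4 | 3-bromo-2-[(3,5-dimethoxyphenyl)(hydroxy)methyl]-5-methoxyphenol (racemic) | COc1cc(O)c(C(O)c2cc(OC)cc(OC)c2)c(Br)c1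
F3 | step 4 | racemic trans-4-bromo-3-(3,5-dimethoxyphenyl)-6-methoxy-2-(4-methoxyphenyl)-2,3-dihydro-1-benzofuran (1:1 mixture of 10 and its enantiomer) | Brc1cc(OC)cc2O[C@@H](c3ccc(OC)cc3)[C@H](c3cc(OC)cc(OC)c3)c12.Brc1cc(OC)cc2O[C@H](c3ccc(OC)cc3)[C@@H](c3cc(OC)cc(OC)c3)c12
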